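**Plan**

Numbering used in the text: ring C1 (bears C7H2O), C2 (=CH), C3 (CH–O-tigloyl), C4 (CH–i-Pr), C5 (CH–OH), C6 (C=O); C7 is the exocyclic CH2.
Retrosynthesis cuts, in order: the C3–O acyl bond, the C7–C1 bond (tigloyloxymethyl unit onto an α-iodoenone), the C5–O bond and the C4–i-Pr bond. This leaves p-benzoquinone mono(dimethyl ketal), whose six carbons are the whole ring.
Forward: the ring is present from the start. i-Pr enters by a desymmetrising Cu-catalysed 1,4-addition and O at C5 by enolate hydroxylation; then C1 iodination, Negishi union with (tigloyloxymethyl)zinc iodide, ketal → C3 ketone → C3 alcohol → tiglate, and desilylation.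
Stereochemistry: C4 comes from the chiral Cu–phosphoramidite catalyst; C5–O and C3–O are both relayed from C4, because oxidant and hydride each enter anti to the isopropyl group.
Enabling feature: C1 is the α-carbon of a cyclohex-2-enone whose β-carbon C2 is an unsubstituted CH, so C1 can take iodine and then palladium. C7 carries only oxygen (no β-H), so its zinc reagent is stable, and it arrives already esterified, so the primary tiglate never has to be distinguished from the C5 hydroxyl.

Key step: step 7

Assumption: the (S,R,R)-phosphoramidite is taken to show the same facial preference with dienone 1 and i-Pr2Zn as it does with cyclohex-2-enone; if it proves opposite, the enantiomeric ligand is used.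

**Route**

Step 1
Reactants: 1 4,4-dimethoxycyclohexa-2,5-dien-1-one; 2 diisopropylzinc
Product: 4 (5S)-5-isopropyl-4,4-dimethoxycyclohex-2-en-1-one, via isopropylzinc dienolate 3 (not isolated)
Conditions: Cu(OTf)2 (2 mol %), (S,R,R)-BINOL bis(1-phenylethyl)amine phosphoramidite (4 mol %), toluene, −30 °C; aq NH4Cl
Reagents that add atoms: none
Why: Cu/phosphoramidite-catalysed 1,4-addition of a dialkylzinc desymmetrises the quinone monoketal; the catalyst should set the isopropyl-bearing centre, and the zinc enolate formed protects the product from a second addition.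

Step 2
Reactants: 4 (5S)-5-isopropyl-4,4-dimethoxycyclohex-2-en-1-one
Product: 6 (5R,6R)-6-hydroxy-5-isopropyl-4,4-dimethoxycyclohex-2-en-1-one, via potassium dienolate 5 (not isolated)
Conditions: KHMDS, THF, −78 °C; Davis oxaziridine, −78 °C; AcOH
Reagents that add atoms: 3-phenyl-2-(phenylsulfonyl)oxaziridine, O=S(=O)(N1OC1c1ccccc1)c1ccccc1
Why: Deprotonation can only occur at the α'-CH2 (the γ-carbon is a ketal), and Davis enolate hydroxylation should deliver oxygen to the face opposite the adjacent isopropyl group, giving the trans hydroxy ketone (the descriptor change at the isopropyl carbon is a CIP priority effect only).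

Step 3
Reactants: 6 (5R,6R)-6-hydroxy-5-isopropyl-4,4-dimethoxycyclohex-2-en-1-one
Product: 7 (5R,6R)-6-[(tert-butyldimethylsilyl)oxy]-5-isopropyl-4,4-dimethoxycyclohex-2-en-1-one
Conditions: TBSCl, imidazole, DMF, rt
Reagents that add atoms: tert-butyldimethylsilyl chloride, CC(C)(C)[Si](C)(C)Cl
Why: Standard silylation of a secondary alcohol; the silyl ether keeps this hydroxyl out of the later acylation and should survive the brief acid of step 8.

Step 4
Reactants: 7 (5R,6R)-6-[(tert-butyldimethylsilyl)oxy]-5-isopropyl-4,4-dimethoxycyclohex-2-en-1-one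
Product: 8 (5R,6R)-6-[(tert-butyldimethylsilyl)oxy]-2-iodo-5-isopropyl-4,4-dimethoxycyclohex-2-en-1-one
Conditions: I2, pyridine/CH2Cl2 (1:1), 0 °C to rt
Reagents that add atoms: iodine, II
Why: Pyridine-mediated α-iodination of an enone (Baylis–Hillman-type addition of pyridine to the free β-CH, iodination of the enolate, elimination of pyridine), which needs no strong base and leaves the ketal and silyl ether alone.

Step 5
Reactants: 9 tigloyl chloride [(2E)-2-methylbut-2-enoyl chloride]; 10 paraformaldehyde
Product: 11 chloromethyl (2E)-2-methylbut-2-enoate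
Conditions: ZnCl2 (2 mol %), neat, 70 °C; distillation
Reagents that add atoms: none
Why: Lewis-acid-catalysed insertion of formaldehyde into an acyl chloride is the classical chloromethyl ester synthesis; no base is present, so the E-alkene should be untouched.

Step 6
Reactants: 11 chloromethyl (2E)-2-methylbut-2-enoate
Product: 12 iodomethyl (2E)-2-methylbut-2-enoate
Conditions: NaI, acetone, rt, dark
Reagents that add atoms: sodium iodide, [Na+].[I-]
Why: Finkelstein exchange, driven by precipitation of NaCl, gives the iodide needed for zinc insertion.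

Step 7
Reactants: 8 (5R,6R)-6-[(tert-butyldimethylsilyl)oxy]-2-iodo-5-isopropyl-4,4-dimethoxycyclohex-2-en-1-one; 12 iodomethyl (2E)-2-methylbut-2-enoate
Product: 14 [(4R,5R)-5-[(tert-butyldimethylsilyl)oxy]-4-isopropyl-3,3-dimethoxy-6-oxocyclohex-1-en-1-yl]methyl (2E)-2-methylbut-2-enoate, via (tigloyloxymethyl)zinc iodide 13 (not isolated)
Conditions: 12, Zn dust (activated with BrCH2CH2Br/TMSCl), THF, 15 °C, solution decanted from excess Zn; then 8, Pd2(dba)3 (2.5 mol %), P(2-furyl)3 (10 mol %), THF/NMP, rt
Reagents that add atoms: none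
Why: Zinc inserts into the C–I bond of 12 to give the α-acyloxyalkylzinc iodide 13; Pd(0) adds oxidatively to the C(sp2)–I bond of α-iodoenone 8, the CH2 group passes from zinc to palladium, and reductive elimination forms the C(sp2)–C(sp3) bond. The closest known reaction type is the Negishi coupling of α-iodoenones with alkylzinc halides, together with the use of (acyloxymethyl)zinc iodides (pivalate, benzoate) as protected hydroxymethyl donors in Pd-catalysed couplings. No ring is closed and no stereocentre is created, and the neutral conditions should leave the epimerisable silyloxy-bearing centre next to the ketone untouched. The transferred carbon carries oxygen and no β-hydrogen, so neither the zinc nor the palladium alkyl can undergo β-hydride elimination. The step needs chemoselectivity for the C–I bond over the enone and ketone (alkylzinc iodides do not add to either without copper or Lewis-acid activation) and over the allylic ester that is formed; the latter should be secured by the much faster oxidative addition of the vinyl iodide with the weakly donating tri(2-furyl)phosphine and by stopping at full conversion of 8.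

Step 8
Reactants: 14 [(4R,5R)-5-[(tert-butyldimethylsilyl)oxy]-4-isopropyl-3,3-dimethoxy-6-oxocyclohex-1-en-1-yl]methyl (2E)-2-methylbut-2-enoate
Product: 15 [(4R,5R)-5-[(tert-butyldimethylsilyl)oxy]-4-isopropyl-3,6-dioxocyclohex-1-en-1-yl]methyl (2E)-2-methylbut-2-enoate
Conditions: p-TsOH·H2O (cat.), acetone/H2O, 0 °C to rt; used directly
Reagents that add atoms: water, O
Why: Acid-catalysed hydrolysis (transketalisation to acetone) of the dimethyl ketal unmasks the second carbonyl; contact is kept short and cold because the ene-dione could tautomerise to a hydroquinone.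

Step 9
Reactants: 15 [(4R,5R)-5-[(tert-butyldimethylsilyl)oxy]-4-isopropyl-3,6-dioxocyclohex-1-en-1-yl]methyl (2E)-2-methylbut-2-enoate
Product: 16 [(3S,4S,5R)-5-[(tert-butyldimethylsilyl)oxy]-3-hydroxy-4-isopropyl-6-oxocyclohex-1-en-1-yl]methyl (2E)-2-methylbut-2-enoate
Conditions: NaBH4, CeCl3·7H2O, MeOH, −78 °C
Reagents that add atoms: none
Why: Luche 1,2-reduction should take the carbonyl next to the ring CH= rather than the one flanked by the substituted alkene carbon and the silyloxy carbon, and hydride should enter anti to the adjacent pseudo-axial isopropyl group (Felkin–Anh), placing the new hydroxyl cis to isopropyl; the esters are inert under these conditions.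

Step 10
Reactants: 16 [(3S,4S,5R)-5-[(tert-butyldimethylsilyl)oxy]-3-hydroxy-4-isopropyl-6-oxocyclohex-1-en-1-yl]methyl (2E)-2-methylbut-2-enoate; 9 tigloyl chloride
Product: 17 [(3S,4S,5R)-5-[(tert-butyldimethylsilyl)oxy]-4-isopropyl-3-{[(2E)-2-methylbut-2-enoyl]oxy}-6-oxocyclohex-1-en-1-yl]methyl (2E)-2-methylbut-2-enoate
Conditions: pyridine, CH2Cl2, 0 °C to rt (no DMAP)
Reagents that add atoms: none
Why: Acylation of the only free hydroxyl with an acid chloride and pyridine, which is too weak a base and nucleophile to isomerise the tiglate, eliminate the γ-acyloxy group or attack the allylic ester.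

Step 11
Reactants: 17 [(3S,4S,5R)-5-[(tert-butyldimethylsilyl)oxy]-4-isopropyl-3-{[(2E)-2-methylbut-2-enoyl]oxy}-6-oxocyclohex-1-en-1-yl]methyl (2E)-2-methylbut-2-enoate
Product: 18 [(3S,4R,5R)-5-hydroxy-4-isopropyl-3-{[(2E)-2-methylbut-2-enoyl]oxy}-6-oxocyclohex-1-en-1-yl]methyl (2E)-2-methylbut-2-enoate (target)
Conditions: HF·pyridine, pyridine/THF, 0 °C to rt
Reagents that add atoms: none
Why: Fluoride cleavage of the silyl ether under buffered acidic conditions avoids the basic media in which the γ-acyloxy enone could eliminate and aromatise (the descriptor change at the isopropyl carbon is again a CIP priority effect).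

**Compound list**

1 | 4,4-dimethoxycyclohexa-2,5-dien-1-one | COC1(OC)C=CC(=O)C=C1 | starting material
2 | diisopropylzinc | CC(C)[Zn]C(C)C | starting material
3 | isopropylzinc (3R)-3-isopropyl-4,4-dimethoxycyclohexa-1,5-dien-1-olate | C1=CC(OC)(OC)[C@H](C(C)C)C=C1O[Zn]C(C)C | intermediate (not isolated)
4 | (5S)-5-isopropyl-4,4-dimethoxycyclohex-2-en-1-one | C1=CC(OC)(OC)[C@H](C(C)C)CC1=O | intermediate
5 | potassium (3R)-3-isopropyl-4,4-dimethoxycyclohexa-1,5-dien-1-olate | C1=CC(OC)(OC)[C@H](C(C)C)C=C1[O-].[K+] | intermediate (not isolated)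
6 | (5R,6R)-6-hydroxy-5-isopropyl-4,4-dimethoxycyclohex-2-en-1-one | C1=CC(OC)(OC)[C@H](C(C)C)[C@@H](O)C1=O | intermediate
7 | (5R,6R)-6-[(tert-butyldimethylsilyl)oxy]-5-isopropyl-4,4-dimethoxycyclohex-2-en-1-one | C1=CC(OC)(OC)[C@H](C(C)C)[C@@H](O[Si](C)(C)C(C)(C)C)C1=O | intermediate
8 | (5R,6R)-6-[(tert-butyldimethylsilyl)oxy]-2-iodo-5-isopropyl-4,4-dimethoxycyclohex-2-en-1-one | IC1=CC(OC)(OC)[C@H](C(C)C)[C@@H](O[Si](C)(C)C(C)(C)C)C1=O | intermediate
9 | tigloyl chloride, (2E)-2-methylbut-2-enoyl chloride | C/C=C(\C)C(=O)Cl | starting material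
10 | paraformaldehyde (formaldehyde unit shown) | C=O | starting material
11 | chloromethyl (2E)-2-methylbut-2-enoate | C/C=C(\C)C(=O)OCCl | intermediate
12 | iodomethyl (2E)-2-methylbut-2-enoate | C/C=C(\C)C(=O)OCI | intermediate
13 | (tigloyloxymethyl)zinc iodide | C/C=C(\C)C(=O)OC[Zn]I | intermediate (not isolated)
14 | [(4R,5R)-5-[(tert-butyldimethylsilyl)oxy]-4-isopropyl-3,3-dimethoxy-6-oxocyclohex-1-en-1-yl]methyl (2E)-2-methylbut-2-enoate | C/C=C(\C)C(=O)OCC1=CC(OC)(OC)[C@H](C(C)C)[C@@H](O[Si](C)(C)C(C)(C)C)C1=O | intermediate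
15 | [(4R,5R)-5-[(tert-butyldimethylsilyl)oxy]-4-isopropyl-3,6-dioxocyclohex-1-en-1-yl]methyl (2E)-2-methylbut-2-enoate | C/C=C(\C)C(=O)OCC1=CC(=O)[C@H](C(C)C)[C@@H](O[Si](C)(C)C(C)(C)C)C1=O | intermediate
16 | [(3S,4S,5R)-5-[(tert-butyldimethylsilyl)oxy]-3-hydroxy-4-isopropyl-6-oxocyclohex-1-en-1-yl]methyl (2E)-2-methylbut-2-enoate | C/C=C(\C)C(=O)OCC1=C[C@H](O)[C@H](C(C)C)[C@@H](O[Si](C)(C)C(C)(C)C)C1=O | intermediate
17 | [(3S,4S,5R)-5-[(tert-butyldimethylsilyl)oxy]-4-isopropyl-3-{[(2E)-2-methylbut-2-enoyl]oxy}-6-oxocyclohex-1-en-1-yl]methyl (2E)-2-methylbut-2-enoate | C/C=C(\C)C(=O)OCC1=C[C@H](OC(=O)/C(C)=C/C)[C@H](C(C)C)[C@@H](O[Si](C)(C)C(C)(C)C)C1=O | intermediate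
18 | [(3S,4R,5R)-5-hydroxy-4-isopropyl-3-{[(2E)-2-methylbut-2-enoyl]oxy}-6-oxocyclohex-1-en-1-yl]methyl (2E)-2-methylbut-2-enoate | C/C=C(\C)C(=O)OCC1=C[C@H](OC(=O)/C(C)=C/C)[C@H](C(C)C)[C@@H](O)C1=O | target

**Count**

Total steps: 11. Longest linear sequence: 9 (steps 1–4 and 7–11); steps 5 and 6 make the coupling partner.

**Steps most likely to fail**

Step 9. The hydride may be delivered to the wrong face of the carbonyl, because the ring can react through either half-chair; competing transfer to the other, more shielded carbonyl is the lesser worry. The fallback sets out from 15 and does not discard the epimer. If reduction gives mainly [(3R,4S,5R)-5-[(tert-butyldimethylsilyl)oxy]-3-hydroxy-4-isopropyl-6-oxocyclohex-1-en-1-yl]methyl (2E)-2-methylbut-2-enoate F1, the centre is corrected during esterification. Mitsunobu reaction of F1 with tiglic acid (PPh3, DIAD, toluene, 0 °C) should invert the carbinol carbon and install the tiglate in one operation. The sequence returns to the route at 17 and replaces steps 9 and 10.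

Step 7. The α-acyloxyalkylzinc reagent may decompose before transmetalation, or palladium may ionise the allylic ester of the product and carry it on to over-coupled material. The fallback sets out from 8 and transfers an unacylated carbon instead. Stille coupling with (tributylstannyl)methanol (Pd(PPh3)4, dioxane, 80 °C) should give (5R,6R)-6-[(tert-butyldimethylsilyl)oxy]-2-(hydroxymethyl)-5-isopropyl-4,4-dimethoxycyclohex-2-en-1-one F2, an allylic alcohol that palladium cannot ionise. Acylation of F2 with tigloyl chloride 9 and pyridine returns to the route at 14.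

Step 1. Transfer of the secondary alkyl group from zinc may be slow or poorly enantioselective. The fallback sets out from 1 and uses a Hayashi–Miyaura addition: isopropenylboronic acid pinacol ester, Rh(I)/(S)-BINAP, aqueous KOH, dioxane. This should give (5S)-4,4-dimethoxy-5-(prop-1-en-2-yl)cyclohex-2-en-1-one F3. Hydrogenation of the 1,1-disubstituted alkene of F3 with Wilkinson's catalyst (H2, benzene), which should spare the hindered conjugated alkene, returns to the route at 4.

**Further compounds**

F1 | step 9 | [(3R,4S,5R)-5-[(tert-butyldimethylsilyl)oxy]-3-hydroxy-4-isopropyl-6-oxocyclohex-1-en-1-yl]methyl (2E)-2-methylbut-2-enoate | C/C=C(\C)C(=O)OCC1=C[C@@H](O)[C@H](C(C)C)[C@@H](O[Si](C)(C)C(C)(C)C)C1=O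
F2 | step 7 | (5R,6R)-6-[(tert-butyldimethylsilyl)oxy]-2-(hydroxymethyl)-5-isopropyl-4,4-dimethoxycyclohex-2-en-1-one | OCC1=CC(OC)(OC)[C@H](C(C)C)[C@@H](O[Si](C)(C)C(C)(C)C)C1=O
F3 | step 1 | (5S)-4,4-dimethoxy-5-(prop-1-en-2-yl)cyclohex-2-en-1-one | C1=CC(OC)(OC)[C@H](C(C)=C)CC1=O
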